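## Retrosynthetic overview

1. The target is (2R)-naringenin joined through C-6 to C-6' of luteolin, with one stereocentre at C-2 of the flavanone. Both halves are bought as flavonoids: (±)-naringenin 1, re-opened to its biosynthetic precursor naringenin chalcone 2, and luteolin 3, which brings the flavone ring C ready-made.
2. Biaryl bond (oxidative phenol coupling, no ring formed): luteolin o-quinone 4, made in the flask from 3, is arylated at C-6' by the phloroglucinol ring of 2. The two free carbons of that ring are equivalent, so a single biaryl chalcone 5 results.
3. Last ring and the stereocentre: a chalcone-isomerase-type asymmetric oxa-Michael closure of 5 through the unhindered 6'-OH gives the 6-linked (2R)-flavanone 6.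
4. Ring order: all carbocycles and the flavone ring C are present throughout; the flavanone ring C is opened in step 1 and re-formed enantioselectively in step 3.

Assumption: the C-6–C-6' biaryl axis (three ortho substituents, two of them OH) is taken to rotate freely at room temperature, since the target SMILES carries no axial descriptor; the quinine-derived catalyst of step 3 is taken to give the (2R) sense, and its quinidine-derived pseudoenantiomer is substituted if CD analysis of 6 shows (2S).

## Route

Step 1
Reactants: 1 (±)-naringenin
Product: 2 naringenin chalcone
Conditions: 50% aq KOH, N2, rt, 30 min; then poured into ice-cold 6 M HCl (to pH 1), filtered at once, dried in vacuo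
Reagents that add atoms: none
Why: Retro-oxa-Michael (E1cB) ring opening of a 5-hydroxyflavanone, in which concentrated alkali favours the ring-opened E-chalcone and rapid acidification at 0 °C protonates it faster than it can re-close, because closure needs a free ortho-phenolate; the stereocentre of 1 is deliberately erased.

Step 2
Reactants: 2 naringenin chalcone (3 equiv); 3 luteolin (1 equiv)
Product: 5 3'-(luteolin-6'-yl)naringenin chalcone, via luteolin 3',4'-quinone 4 (not isolated)
Conditions: NaIO4 (0.9 equiv, aq, added over 2 h), THF–aq NaOAc/AcOH buffer (pH 4.5) 2:1, 0 °C, dark, Ar; C18 chromatography (MeCN–H2O, 0.1% HCO2H), excess 2 recovered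
Reagents that add atoms: none
Why: Biomimetic oxidative phenol cross-coupling by Michael addition to an o-quinone (quinone arylation, as in the biaryl dehydrodimers of flavan-3-ols), in which periodate oxidises only the catechol of 3 through its cyclic ester, the electron-rich ring of 2 adds to C-6' of 4 (β-carbon of the C-4' enone and the less hindered ortho site) and re-aromatisation returns the catechol; C-3' and C-5' of 2 are equivalent, so only one constitution can form, and at pH 4.5 and 0 °C neither chalcone closes to a flavanone.

Step 3
Reactants: 5 3'-(luteolin-6'-yl)naringenin chalcone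
Product: 6 (2R)-6-(luteolin-6'-yl)naringenin (target)
Conditions: N-[3,5-bis(trifluoromethyl)phenyl]-N'-[(8α,9S)-6'-methoxycinchonan-9-yl]thiourea (C29H28F6N4OS, quinine-derived, 20 mol %), THF, −25 °C, 72 h; C18 chromatography (MeCN–H2O, 0.1% HCO2H)
Reagents that add atoms: none
Why: Proposed new method: the bifunctional cinchona thiourea acts as a small-molecule chalcone isomerase, its quinuclidine nitrogen deprotonating the unhindered 6'-OH (the 2'-OH is shielded by the twisted biaryl and stays hydrogen-bonded to the carbonyl as the future 5-OH) while the thiourea binds the enone carbonyl, so that the phenolate adds 6-endo-trig to one enantiotopic face of the β-carbon inside the chiral ion pair and C-2 is set as R under catalyst control; the closest known reaction type is the cinchona-thiourea-catalysed intramolecular oxa-Michael addition of phenols to activated enones that gives flavanones and chromanones, here extended to an unactivated, unprotected 2',6'-dihydroxychalcone and run cold and stopped at full conversion because retro-Michael opening would racemise the product.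

## Compound list

1 | (±)-naringenin, racemic 5,7-dihydroxy-2-(4-hydroxyphenyl)chroman-4-one | O=C1CC(c2ccc(O)cc2)Oc2cc(O)cc(O)c21 | starting material
2 | naringenin chalcone, (E)-3-(4-hydroxyphenyl)-1-(2,4,6-trihydroxyphenyl)prop-2-en-1-one | O=C(/C=C/c1ccc(O)cc1)c1c(O)cc(O)cc1O | intermediate
3 | luteolin, 2-(3,4-dihydroxyphenyl)-5,7-dihydroxy-4H-chromen-4-one | O=c1cc(-c2ccc(O)c(O)c2)oc2cc(O)cc(O)c12 | starting material
4 | luteolin 3',4'-quinone, 4-(5,7-dihydroxy-4-oxo-4H-chromen-2-yl)cyclohexa-3,5-diene-1,2-dione | O=C1C=CC(c2cc(=O)c3c(O)cc(O)cc3o2)=CC1=O | intermediate (not isolated)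
5 | 3'-(luteolin-6'-yl)naringenin chalcone, 2-{4,5-dihydroxy-2-[2,4,6-trihydroxy-3-[(E)-3-(4-hydroxyphenyl)prop-2-enoyl]phenyl]phenyl}-5,7-dihydroxy-4H-chromen-4-one | O=C(/C=C/c1ccc(O)cc1)c1c(O)cc(O)c(-c2cc(O)c(O)cc2-c2cc(=O)c3c(O)cc(O)cc3o2)c1O | intermediate
6 | (2R)-6-[2-(5,7-dihydroxy-4-oxo-4H-chromen-2-yl)-4,5-dihydroxyphenyl]-5,7-dihydroxy-2-(4-hydroxyphenyl)-2,3-dihydro-4H-chromen-4-one | O=C1C[C@H](c2ccc(O)cc2)Oc2cc(O)c(-c3cc(O)c(O)cc3-c3cc(=O)c4c(O)cc(O)cc4o3)c(O)c21 | target

## Step count and risks

Total steps: 3. Longest linear sequence: 3 steps (1 → 2 → 5 → 6); luteolin 3 enters in step 2.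

**Step 2 (most likely to fail).** The product catechol 5 is more electron-rich than luteolin and can be re-oxidised by 4 or by periodate. Luteolin can also couple with itself through its own ring A, and some 2 may be lost. Sub-stoichiometric oxidant, slow addition and excess 2 are the safeguards, and a yield of 25–40% is a realistic expectation. The fallback sets out from 1 and 3 and comes back at 5. The quinone 4 is generated in the same way but is trapped at pH 5.5 by a tenfold excess of the cheap, robust flavanone 1 itself. This gives a mixture of the racemic 6-linked flavanone F1 and the racemic 8-linked flavanone F2. The mixture is not separated, because alkaline ring opening (50% aq KOH, N2, 0 °C, then cold HCl, as in step 1) turns both regioisomers into the one chalcone 5: its phloroglucinol ring is the same whichever oxygen had been in the ring.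

**Step 3.** The eight free phenols may protonate or bind the catalyst and lower the ee. Some closure through the hindered 2'-OH would give the 8-linked isomer. Slow retro-Michael opening can erode the ee. The fallback sets out from 2 (with 3) and comes back at 6. The stereocentre is set first on the small chalcone 2 with the same catalyst (10 mol %, toluene–THF, −25 °C), where the closure is much nearer to precedent. This gives (R)-naringenin F3, whose ee can be raised by recrystallisation or chiral HPLC before further use. F3 (3 equiv) then serves as the nucleophile toward 4 under the conditions of step 2; a 5-hydroxyflavanone does not racemise at pH 4.5 and 0 °C. The coupling gives 6 together with the (2R)-8-linked regioisomer F4, which is removed by reversed-phase HPLC.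

**Step 1.** Partial re-closure during acidification gives 2 contaminated with 1, which would later carry racemic flavanone through the route. The fallback sets out from 1 and comes back at 2. The ring is opened with irreversible trapping: NaH (6 equiv) in DMF at 0 °C, then MOMCl (6 equiv), gives the tetrakis(methoxymethyl) ether of naringenin chalcone F5. F5 cannot re-close and is purified on silica. HCl in MeOH at room temperature then removes the four methoxymethyl groups to give 2.

## Further compounds

F1 | step 2 | racemic 6-(luteolin-6'-yl)naringenin (racemate of 6) | O=C1CC(c2ccc(O)cc2)Oc2cc(O)c(-c3cc(O)c(O)cc3-c3cc(=O)c4c(O)cc(O)cc4o3)c(O)c21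
F2 | step 2 | racemic 8-(luteolin-6'-yl)naringenin | O=C1CC(c2ccc(O)cc2)Oc2c(-c3cc(O)c(O)cc3-c3cc(=O)c4c(O)cc(O)cc4o3)c(O)cc(O)c21
F3 | step 3 | (R)-naringenin, (2R)-5,7-dihydroxy-2-(4-hydroxyphenyl)chroman-4-one | O=C1C[C@H](c2ccc(O)cc2)Oc2cc(O)cc(O)c21
F4 | step 3 | (2R)-8-(luteolin-6'-yl)naringenin | O=C1C[C@H](c2ccc(O)cc2)Oc2c(-c3cc(O)c(O)cc3-c3cc(=O)c4c(O)cc(O)cc4o3)c(O)cc(O)c21
F5 | step 1 | (E)-3-[4-(methoxymethoxy)phenyl]-1-[2,4,6-tris(methoxymethoxy)phenyl]prop-2-en-1-one | COCOc1ccc(/C=C/C(=O)c2c(OCOC)cc(OCOC)cc2OCOC)cc1
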